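**Retrosynthetic overview**

- The target is an 8,6'-linked bicoumarin: unit A (4,7-dimethoxy-5-methylcoumarin, joined through C8 of ring A) and unit B (7-hydroxy-4-methoxy-5-methylcoumarin, joined through C6' of ring B). The one strategic disconnection is the C8–C6' biaryl bond.
- The bond is made between two intact coumarins of like (nucleophilic) polarity. C8 of unit A is reversed in polarity as an aryllead triacetate, made in the flask from the 8-boronic acid, and is delivered to C6' of the free phenol of unit B (Pinhey arylation).
- Enabling feature: the free hydroxyl on C7' of ring B sits directly beside the biaryl carbon C6', so O7' can bind lead and hand the aryl group to its ortho carbon. The other ortho carbon, C8', carries a temporary bromine. C8 of ring A lies between two oxygen atoms (O7 and ring oxygen O1), the site of directed lithiation in orcinol dimethyl ether.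
- Both halves come from one intermediate, 8-bromo-4,7-dihydroxy-5-methylcoumarin. Its bromine is the borylation handle for unit A and the blocking group for unit B, and is removed by hydrogenolysis at the end.
- Ring order: the benzene ring is bought (3,5-dimethoxytoluene); the pyranone ring is closed once, before the route divides (2-hydroxyacetophenone plus diethyl carbonate); the biaryl bond follows; no further ring is formed.

Key step: step 8

Assumption: the target is drawn without a descriptor for the C8–C6' axis, so the route is planned for the racemate (the tetra-ortho-substituted axis is expected to be configurationally stable).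

**Route**

Step 1
Reactants: 1 3,5-dimethoxytoluene
Product: 3 2-bromo-1,3-dimethoxy-5-methylbenzene, via aryllithium 2 (not isolated)
Conditions: n-BuLi, THF, 0 °C to rt; then BrCH2CH2Br, -78 °C to rt
Reagents that add atoms: 1,2-dibromoethane BrCCBr
Why: Directed ortho-metalation, in which the C–H between the two methoxy groups is the most acidic ring position and is lithiated selectively, followed by bromine transfer from 1,2-dibromoethane to the aryllithium with loss of ethene.

Step 2
Reactants: 3 2-bromo-1,3-dimethoxy-5-methylbenzene
Product: 4 1-(3-bromo-2,4-dimethoxy-6-methylphenyl)ethan-1-one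
Conditions: AcOH, (CF3CO)2O, H3PO4 (cat.), CH2Cl2, 0 °C to rt
Reagents that add atoms: acetic acid CC(=O)O
Why: Friedel–Crafts acylation by the mixed anhydride acetyl trifluoroacetate, where the two free ring positions are equivalent and each is para to one methoxy group, so only one ketone can form.

Step 3
Reactants: 4 1-(3-bromo-2,4-dimethoxy-6-methylphenyl)ethan-1-one
Product: 5 1-(3-bromo-2,4-dihydroxy-6-methylphenyl)ethan-1-one
Conditions: BBr3, CH2Cl2, -78 °C to rt; then H2O
Reagents that add atoms: none
Why: Lewis-acid cleavage of both aryl methyl ethers by BBr3 (the ether ortho to the ketone is assisted by chelation), with the aryl bromide and the ketone inert.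

Step 4
Reactants: 5 1-(3-bromo-2,4-dihydroxy-6-methylphenyl)ethan-1-one
Product: 7 8-bromo-4,7-dihydroxy-5-methyl-2H-chromen-2-one, via beta-keto ester 6 (not isolated)
Conditions: NaH, (EtO)2CO, toluene, 110 °C; then HCl (aq)
Reagents that add atoms: diethyl carbonate CCOC(=O)OCC
Why: Claisen-type C-ethoxycarbonylation of the methyl ketone enolate followed by lactonisation onto the ortho phenoxide (the standard 4-hydroxycoumarin synthesis from 2-hydroxyacetophenones), with the para phenoxide a spectator because any aryl carbonate formed reverts under ethoxide.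

Step 5
Reactants: 7 8-bromo-4,7-dihydroxy-5-methyl-2H-chromen-2-one
Product: 8 8-bromo-4,7-dimethoxy-5-methyl-2H-chromen-2-one
Conditions: Me2SO4, K2CO3, acetone, 56 °C
Reagents that add atoms: dimethyl sulfate COS(=O)(=O)OC
Why: Williamson O-methylation of both the phenoxide and the vinylogous carboxylate at C4, where the hard electrophile dimethyl sulfate favours O- over C3-alkylation and the 4-methoxycoumarin over the 2-methoxychromone.

Step 6
Reactants: 8 8-bromo-4,7-dimethoxy-5-methyl-2H-chromen-2-one
Product: 10 (4,7-dimethoxy-5-methyl-2-oxo-2H-chromen-8-yl)boronic acid, via pinacol boronate 9 (not isolated)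
Conditions: B2pin2, Pd2(dba)3 (cat.), SPhos, KOAc, 1,4-dioxane, 100 °C; filter, evaporate; then NaIO4, NH4OAc, acetone/H2O, rt
Reagents that add atoms: bis(pinacolato)diboron CC1(C)OB(OC1(C)C)B1OC(C)(C)C(C)(C)O1; water O
Why: Miyaura borylation of the di-ortho-substituted aryl bromide with an SPhos-ligated zerovalent palladium catalyst, followed by periodate cleavage of the pinacol ester to free the boronic acid needed for boron-to-lead exchange.

Step 7
Reactants: 7 8-bromo-4,7-dihydroxy-5-methyl-2H-chromen-2-one
Product: 11 8-bromo-7-hydroxy-4-methoxy-5-methyl-2H-chromen-2-one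
Conditions: MeOH, H2SO4 (cat.), 65 °C
Reagents that add atoms: methanol CO
Why: Acid-catalysed (Fischer-type) etherification of a vinylogous carboxylic acid, in which only the 4-hydroxyl is exchanged for methoxy by addition–elimination of methanol at C4 while the ordinary phenol at C7 cannot react under these conditions.

Step 8
Reactants: 10 (4,7-dimethoxy-5-methyl-2-oxo-2H-chromen-8-yl)boronic acid; 11 8-bromo-7-hydroxy-4-methoxy-5-methyl-2H-chromen-2-one
Product: 13 8'-bromo-7'-hydroxy-4,4',7-trimethoxy-5,5'-dimethyl-2H,2'H-[8,6'-bichromene]-2,2'-dione, via aryllead triacetate 12 (not isolated)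
Conditions: 10 (slight excess), Pb(OAc)4, Hg(OAc)2 (cat.), CHCl3, 40 °C; then 11, pyridine, CHCl3, 60 °C
Reagents that add atoms: none
Why: Pinhey arylation with the aryllead reagent made in the flask: boron-to-lead exchange turns boronic acid 10 into aryllead triacetate 12, in which the normally nucleophilic C8 of ring A is bound to tetravalent lead and acts as an aryl cation equivalent, so two electron-rich aryl carbons of like polarity can be joined. Phenol 11 displaces one acetate on lead through O7', and ligand coupling through a cyclic transition state moves the aryl group from lead to the ortho carbon C6', giving a 6-aryl-cyclohexa-2,4-dienone and Pb(OAc)2 (divalent lead), after which tautomerisation restores the phenol. The closest known reaction type is the ortho C-arylation of phenols by aryllead triacetates in CHCl3/pyridine, which is little affected by ortho substituents, is fastest with ortho-alkoxy aryllead reagents and is an established entry to biaryls with three or four ortho substituents. No ring is closed and no stereocentre is created; the new axis should form as the racemate because nothing in the step is chiral. The step needs C- over O-arylation and C6' over C8' and C3': the lead-bound pathway delivers the aryl group only to a carbon ortho to O7', C8' is blocked by bromine (ipso attack there would be hindered and could not rearomatise), the para carbon C4a' is a ring-fusion carbon and C3' of the pyranone cannot be reached from O7'. Because the directing hydroxyl is the one free hydroxyl of the target and all methoxy groups are already in place, the step should give the complete skeleton and oxygenation pattern without any protecting group.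

Step 9
Reactants: 13 8'-bromo-7'-hydroxy-4,4',7-trimethoxy-5,5'-dimethyl-2H,2'H-[8,6'-bichromene]-2,2'-dione
Product: 14 7'-hydroxy-4,4',7-trimethoxy-5,5'-dimethyl-2H,2'H-[8,6'-bichromene]-2,2'-dione
Conditions: H2 (1 atm), Pd/C, NaOAc, MeOH/EtOAc, rt
Reagents that add atoms: none
Why: Catalytic hydrogenolysis (hydrodehalogenation) of the aryl bromide on Pd/C with NaOAc as acid scavenger, under which the electron-rich trisubstituted 3,4-double bonds of the two 4-methoxycoumarins should not be reduced.

**Compound list**

1 | 3,5-dimethoxytoluene (orcinol dimethyl ether) | COc1cc(C)cc(OC)c1 | starting material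
2 | (2,6-dimethoxy-4-methylphenyl)lithium | [Li]c1c(OC)cc(C)cc1OC | intermediate
3 | 2-bromo-1,3-dimethoxy-5-methylbenzene | COc1cc(C)cc(OC)c1Br | intermediate
4 | 1-(3-bromo-2,4-dimethoxy-6-methylphenyl)ethan-1-one | CC(=O)c1c(C)cc(OC)c(Br)c1OC | intermediate
5 | 1-(3-bromo-2,4-dihydroxy-6-methylphenyl)ethan-1-one | CC(=O)c1c(C)cc(O)c(Br)c1O | intermediate
6 | ethyl 3-(3-bromo-2,4-dihydroxy-6-methylphenyl)-3-oxopropanoate | CCOC(=O)CC(=O)c1c(C)cc(O)c(Br)c1O | intermediate
7 | 8-bromo-4,7-dihydroxy-5-methyl-2H-chromen-2-one | Cc1cc(O)c(Br)c2oc(=O)cc(O)c12 | intermediate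
8 | 8-bromo-4,7-dimethoxy-5-methyl-2H-chromen-2-one | COc1cc(C)c2c(OC)cc(=O)oc2c1Br | intermediate
9 | 4,7-dimethoxy-5-methyl-8-(4,4,5,5-tetramethyl-1,3,2-dioxaborolan-2-yl)-2H-chromen-2-one | COc1cc(C)c2c(OC)cc(=O)oc2c1B1OC(C)(C)C(C)(C)O1 | intermediate
10 | (4,7-dimethoxy-5-methyl-2-oxo-2H-chromen-8-yl)boronic acid | COc1cc(C)c2c(OC)cc(=O)oc2c1B(O)O | intermediate
11 | 8-bromo-7-hydroxy-4-methoxy-5-methyl-2H-chromen-2-one | COc1cc(=O)oc2c(Br)c(O)cc(C)c12 | intermediate
12 | (4,7-dimethoxy-5-methyl-2-oxo-2H-chromen-8-yl)lead triacetate | COc1cc(C)c2c(OC)cc(=O)oc2c1[Pb](OC(C)=O)(OC(C)=O)OC(C)=O | intermediate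
13 | 8'-bromo-7'-hydroxy-4,4',7-trimethoxy-5,5'-dimethyl-2H,2'H-[8,6'-bichromene]-2,2'-dione (racemic biaryl axis) | COc1cc(C)c2c(OC)cc(=O)oc2c1-c1c(O)c(Br)c2oc(=O)cc(OC)c2c1C | intermediate
14 | 7'-hydroxy-4,4',7-trimethoxy-5,5'-dimethyl-2H,2'H-[8,6'-bichromene]-2,2'-dione (racemic biaryl axis) | COc1cc(C)c2c(OC)cc(=O)oc2c1-c1c(O)cc2oc(=O)cc(OC)c2c1C | target

**Step count and risks**

Total step count: 9.
Longest linear sequence: 8 steps (steps 1, 2, 3, 4, 5, 6, 8, 9); step 7 is the one-step branch from 7 to 11.

Steps most likely to fail:

1. Step 8. Ligand coupling at the hindered C6' of an acidic, rather electron-poor phenol may be slow, so that the aryllead reagent decomposes (protodeplumbation or acetoxylation) or attacks the bromine-bearing C8' ipso. The fallback is a cross-coupling of conventional polarity and sets out from 11. Ortho-iodination of the phenol at its only free ortho position (benzyltrimethylammonium dichloroiodate, NaHCO3, CH2Cl2/MeOH, rt) should give 8-bromo-7-hydroxy-6-iodo-4-methoxy-5-methyl-2H-chromen-2-one F1. Suzuki–Miyaura coupling of F1 with boronic acid 10 (Pd(OAc)2, SPhos, K3PO4, toluene/H2O, 80 °C) should then react at the carbon–iodine bond in preference to the more hindered and more electron-rich carbon–bromine bond, and comes back to the route at 13.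

2. Step 6. The di-ortho-oxygenated arylboron species may protodeboronate under the basic coupling conditions or during pinacol cleavage, and the carbon–bromine bond may be reduced at the hindered palladium intermediate. The fallback avoids boron altogether and sets out from 8. Base-free stannylation (Me3SnSnMe3, Pd(PPh3)4, toluene, 110 °C) should give 4,7-dimethoxy-5-methyl-8-(trimethylstannyl)-2H-chromen-2-one F2, a stable aryl donor. Tin-to-lead exchange of F2 (Pb(OAc)4, Hg(OAc)2 (cat.), CHCl3, 40 °C) then gives the aryllead reagent directly, so the route is rejoined at 12 and boronic acid 10 is bypassed.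

3. Step 7. Exchange at the peri-hindered C4 may be incomplete, and acid-catalysed methanolysis may open the lactone. The fallback replaces chemoselective etherification by temporary protection and sets out from 5. Selective protection of the non-chelated hydroxyl (MOMCl, i-Pr2NEt, CH2Cl2, 0 °C) should give 1-[3-bromo-2-hydroxy-4-(methoxymethoxy)-6-methylphenyl]ethan-1-one F3. Ring closure as in step 4 (NaH, (EtO)2CO, toluene, 110 °C) should give 8-bromo-4-hydroxy-7-(methoxymethoxy)-5-methyl-2H-chromen-2-one F4. Methylation (Me2SO4, K2CO3, acetone) should give 8-bromo-4-methoxy-7-(methoxymethoxy)-5-methyl-2H-chromen-2-one F5. Mild acetal cleavage (HCl, MeOH, rt) then comes back to the route at 11.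

Further compounds
F1 | step 8 | 8-bromo-7-hydroxy-6-iodo-4-methoxy-5-methyl-2H-chromen-2-one | COc1cc(=O)oc2c(Br)c(O)c(I)c(C)c12
F2 | step 6 | 4,7-dimethoxy-5-methyl-8-(trimethylstannyl)-2H-chromen-2-one | COc1cc(C)c2c(OC)cc(=O)oc2c1[Sn](C)(C)C
F3 | step 7 | 1-[3-bromo-2-hydroxy-4-(methoxymethoxy)-6-methylphenyl]ethan-1-one | CC(=O)c1c(C)cc(OCOC)c(Br)c1O
F4 | step 7 | 8-bromo-4-hydroxy-7-(methoxymethoxy)-5-methyl-2H-chromen-2-one | COCOc1cc(C)c2c(O)cc(=O)oc2c1Br
F5 | step 7 | 8-bromo-4-methoxy-7-(methoxymethoxy)-5-methyl-2H-chromen-2-one | COCOc1cc(C)c2c(OC)cc(=O)oc2c1Br
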